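**Retrosynthetic overview**

1. Target 31 ⇐ furan 27. The C6–O–C12(=O) enol lactone and its C5=C6 alkene are made last, by singlet-oxygen oxidation of a 2,3,4-trisubstituted furan (C6, C7, C11, C12, O) and a dehydration whose geometry the ring enforces.
2. Ten-membered carbocycle ⇐ open-chain silyl enol ether 22 by an intramolecular Mukaiyama aldol C9→C10. Enabling feature: the C8–O/C10–O 1,3-pair across C9 (aldol retron) lies between two flat five-membered rings, the furan (C5 and C8 cis on C6=C7) and the 2-acetyl-2,3-dihydrofuran (O1–C1=C2, carbonyl at C10), so only C4, C5 and C9 are sp3 in the closing chain.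
3. Seco compound ⇐ (S)-2-methylglycidol as the C3–C4(Me)(O)–C5 linchpin: two successive epoxide openings (alkynyl at C3, furyl at C5) fix C4, a gold-catalysed 5-endo-dig cyclisation gives the dihydrofuran, and C8–C9 enters as a chloroacetyl group.
4. Ring order: furan (bought) → dihydrofuran (step 9) → carbocycle and oxa-bridged nine-membered ring (step 15) → butenolide from the furan (steps 18 and 19).
5. Stereocentres: C4 from the chiral pool, C10 in the key step, C8 by 1,3-syn reduction.

Key step: step 15

Assumption (numbering, as a remark on the chemistry): germacrane numbering is used. C1(=C2) is the enol-ether carbon bonded to C10 and ring oxygen O1, C3 the methylene, C4 the quaternary C–O carbon, C5=C6 the exocyclic alkene, C7=C11 the butenolide alkene, C8 the acyloxy carbinol, C9 the methylene, C10 the tertiary carbinol, C12 the lactone carbonyl, C13 the CH2OAc carbon; the target is 4R,8R,10S with an E C5=C6 bond.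

**Route**

Step 1
Reactants: 1 (S)-but-3-yn-2-ol
Product: 2 triethyl{[(2S)-but-3-yn-2-yl]oxy}silane
Conditions: Et3SiCl, imidazole, DMF, 0 °C to rt
Reagents that add atoms: chlorotriethylsilane CC[Si](CC)(CC)Cl
Why: Imidazole-promoted silyl ether formation on a secondary alcohol; the carbinol centre (future C10) is untouched and is kept defined only so that later intermediates are single diastereomers until it is oxidised in step 13.

Step 2
Reactants: 3 (S)-2-methylglycidol
Product: 4 [(2R)-2-methyloxiran-2-yl]methyl 4-methylbenzenesulfonate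
Conditions: TsCl, Et3N, DMAP (cat.), CH2Cl2, 0 °C
Reagents that add atoms: 4-methylbenzenesulfonyl chloride Cc1ccc(cc1)S(=O)(=O)Cl
Why: O-Sulfonylation of the primary alcohol; no bond to the stereocentre (future C4) is touched, and the descriptor changes from S to R only through the priority rules.

Step 3
Reactants: 2 triethyl{[(2S)-but-3-yn-2-yl]oxy}silane; 4 [(2R)-2-methyloxiran-2-yl]methyl 4-methylbenzenesulfonate
Product: 6 (2R,6S)-2-hydroxy-2-methyl-6-[(triethylsilyl)oxy]hept-4-yn-1-yl 4-methylbenzenesulfonate, via lithium acetylide 5 (not isolated)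
Conditions: n-BuLi, THF, −78 °C; then 4, BF3·OEt2, −78 °C; H2O
Reagents that add atoms: none
Why: BF3-promoted alkynylation of an epoxide (Yamaguchi conditions): the acetylide opens the oxirane by SN2 attack at its unsubstituted CH2 (future C3) faster than it displaces the tosylate, and the C4–O bond is not broken, so C4 is retained.

Step 4
Reactants: 6 (2R,6S)-2-hydroxy-2-methyl-6-[(triethylsilyl)oxy]hept-4-yn-1-yl 4-methylbenzenesulfonate
Product: 7 triethyl({(2S)-5-[(2R)-2-methyloxiran-2-yl]pent-3-yn-2-yl}oxy)silane
Conditions: NaH, THF, 0 °C to rt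
Reagents that add atoms: none
Why: Intramolecular Williamson etherification (3-exo-tet): the tertiary alkoxide displaces the primary tosylate and re-forms an epoxide, now between C4 and C5, again without breaking a bond at C4.

Step 5
Reactants: 8 3,4-dibromofuran
Product: 10 4-bromofuran-3-carbaldehyde, via bromofuryllithium 9 (not isolated)
Conditions: n-BuLi (1.0 equiv), Et2O, −78 °C; then DMF; H2O
Reagents that add atoms: N,N-dimethylformamide CN(C)C=O
Why: Single bromine–lithium exchange on the symmetrical dibromide followed by formylation with DMF; the 3-furyllithium is configurationally stable at −78 °C and the second bromine stays as the handle for C8.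

Step 6
Reactants: 10 4-bromofuran-3-carbaldehyde
Product: 11 (4-bromofuran-3-yl)methanol
Conditions: NaBH4, MeOH, 0 °C
Reagents that add atoms: none
Why: Borohydride reduction of an aldehyde; the aryl bromide is inert.

Step 7
Reactants: 11 (4-bromofuran-3-yl)methanol
Product: 12 [(4-bromofuran-3-yl)methoxy](tert-butyl)dimethylsilane
Conditions: t-BuMe2SiCl, imidazole, DMF, rt
Reagents that add atoms: tert-butyldimethylsilyl chloride CC(C)(C)[Si](C)(C)Cl
Why: Silyl protection of the primary alcohol (future C13–O) so that it survives the organolithium steps.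

Step 8
Reactants: 12 [(4-bromofuran-3-yl)methoxy](tert-butyl)dimethylsilane; 7 triethyl({(2S)-5-[(2R)-2-methyloxiran-2-yl]pent-3-yn-2-yl}oxy)silane
Product: 14 (2R,6S)-1-{3-bromo-4-[(tert-butyldimethylsilyloxy)methyl]furan-2-yl}-2-methyl-6-[(triethylsilyl)oxy]hept-4-yn-2-ol, via bromofuryllithium 13 (not isolated)
Conditions: LiN(iPr)2, THF, −78 °C; then 7, BF3·OEt2, −78 °C; H2O
Reagents that add atoms: none
Why: Deprotonation at the furan α-position flanked by the ring oxygen and the C–Br carbon (the most acidic site), then BF3-assisted SN2 opening of the 2,2-disubstituted epoxide at its CH2 (C5); this forms C5–C6 and liberates the C4 tertiary alcohol with C4 unchanged.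

Step 9
Reactants: 14 (2R,6S)-1-{3-bromo-4-[(tert-butyldimethylsilyloxy)methyl]furan-2-yl}-2-methyl-6-[(triethylsilyl)oxy]hept-4-yn-2-ol
Product: 15 {[4-bromo-5-({(2R)-2-methyl-5-[(1S)-1-(triethylsilyloxy)ethyl]-2,3-dihydrofuran-2-yl}methyl)furan-3-yl]methoxy}(tert-butyl)dimethylsilane
Conditions: Ph3PAuCl (5 mol %), AgOTf (5 mol %), toluene, 0 °C; then Et3N
Reagents that add atoms: none
Why: Gold-catalysed 5-endo-dig hydroalkoxylation of a homopropargylic alcohol: the C4 hydroxyl adds to the gold-activated alkyne at C1 and protodeauration gives the 2,3-dihydrofuran with the C1=C2 enol ether; the 4-exo mode is not accessible and the bromo-substituted furan is too electron-poor to compete as a nucleophile.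

Step 10
Reactants: 15 {[4-bromo-5-({(2R)-2-methyl-5-[(1S)-1-(triethylsilyloxy)ethyl]-2,3-dihydrofuran-2-yl}methyl)furan-3-yl]methoxy}(tert-butyl)dimethylsilane; 16 2-chloro-N-methoxy-N-methylacetamide
Product: 18 2-chloro-1-{4-[(tert-butyldimethylsilyloxy)methyl]-2-({(2R)-2-methyl-5-[(1S)-1-(triethylsilyloxy)ethyl]-2,3-dihydrofuran-2-yl}methyl)furan-3-yl}ethan-1-one, via furyllithium 17 (not isolated)
Conditions: t-BuLi (2.1 equiv), Et2O, −78 °C; then 16, −78 to −40 °C; H2O
Reagents that add atoms: none
Why: Bromine–lithium exchange (faster than any deprotonation at −78 °C) and Weinreb ketone synthesis, whose chelated tetrahedral intermediate prevents over-addition; the chloroacetyl group brings in C8 and C9 and marks C9 as the only carbon that will later become an enol carbon.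

Step 11
Reactants: 18 2-chloro-1-{4-[(tert-butyldimethylsilyloxy)methyl]-2-({(2R)-2-methyl-5-[(1S)-1-(triethylsilyloxy)ethyl]-2,3-dihydrofuran-2-yl}methyl)furan-3-yl}ethan-1-one
Product: 19 2-chloro-1-[4-(hydroxymethyl)-2-({(2R)-5-[(1S)-1-hydroxyethyl]-2-methyl-2,3-dihydrofuran-2-yl}methyl)furan-3-yl]ethan-1-one
Conditions: Et3N·3HF, THF, rt
Reagents that add atoms: none
Why: Fluoride desilylation of both silyl ethers under non-basic, non-nucleophilic conditions, so that the liberated C13 hydroxyl does not displace the α-chloride and the enol ether is not hydrated.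

Step 12
Reactants: 19 2-chloro-1-[4-(hydroxymethyl)-2-({(2R)-5-[(1S)-1-hydroxyethyl]-2-methyl-2,3-dihydrofuran-2-yl}methyl)furan-3-yl]ethan-1-one
Product: 20 [4-(chloroacetyl)-5-({(2R)-5-[(1S)-1-hydroxyethyl]-2-methyl-2,3-dihydrofuran-2-yl}methyl)furan-3-yl]methyl acetate
Conditions: AcCl (1.05 equiv), 2,4,6-collidine, CH2Cl2, −78 °C
Reagents that add atoms: acetyl chloride CC(=O)Cl
Why: Kinetically selective acylation of the primary over the secondary alcohol installs the C13 acetate of the target at this stage.

Step 13
Reactants: 20 [4-(chloroacetyl)-5-({(2R)-5-[(1S)-1-hydroxyethyl]-2-methyl-2,3-dihydrofuran-2-yl}methyl)furan-3-yl]methyl acetate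
Product: 21 [5-{[(2R)-5-acetyl-2-methyl-2,3-dihydrofuran-2-yl]methyl}-4-(chloroacetyl)furan-3-yl]methyl acetate
Conditions: Dess–Martin periodinane, NaHCO3, CH2Cl2, 0 °C
Reagents that add atoms: none
Why: Dess–Martin oxidation of the allylic secondary alcohol gives the C10 ketone conjugated with the enol ether, which removes the temporary carbinol stereocentre and makes the enol ether much less acid-sensitive.

Step 14
Reactants: 21 [5-{[(2R)-5-acetyl-2-methyl-2,3-dihydrofuran-2-yl]methyl}-4-(chloroacetyl)furan-3-yl]methyl acetate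
Product: 22 [5-{[(2R)-5-acetyl-2-methyl-2,3-dihydrofuran-2-yl]methyl}-4-[1-(trimethylsilyloxy)ethenyl]furan-3-yl]methyl acetate
Conditions: Zn dust (activated), Me3SiCl (excess), THF, 0 °C; filtered and used crude
Reagents that add atoms: chlorotrimethylsilane C[Si](C)(C)Cl
Why: Reformatsky-type reductive silylation: zinc metal inserts into the C–Cl bond of the α-chloro ketone and excess Me3SiCl O-silylates the zinc enolate before it can react further, giving the enol ether regiospecifically at C8=C9 while the C10 methyl ketone is never enolised.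

Step 15
Reactants: 22 [5-{[(2R)-5-acetyl-2-methyl-2,3-dihydrofuran-2-yl]methyl}-4-[1-(trimethylsilyloxy)ethenyl]furan-3-yl]methyl acetate
Product: 24 (4R,10S)-13-acetoxy-10-hydroxy-1,4:6,12-diepoxygermacra-1,6,11-trien-8-one (furan-fused ketol), via difluoroboron aldolate 23 (not isolated)
Conditions: BF3·OEt2 (1.5 equiv), CH2Cl2, −78 °C, syringe-pump addition of 22 (final 0.002 M); aq. NaHCO3 at −78 °C
Reagents that add atoms: none
Why: BF3 binds the C10 carbonyl oxygen of the 2-acetyl-2,3-dihydrofuran and the silyl enol ether carbon C9 adds to C10 through an open, antiperiplanar transition state, silicon leaving as Me3SiF and the adduct being held as difluoroboron aldolate 23 until hydrolysis, so that retro-aldol cleavage is suppressed; the closest known reaction type is the intramolecular Mukaiyama aldol addition used to close medium rings. The bond closes the oxa-bridged nine-membered ring O1–C1–C10–C9–C8–C7–C6–C5–C4 in a 9-(enolendo)-exo-trig mode and thereby also the ten-membered carbocycle C1–C10 (10-(enolendo)-exo-trig). The closure should be feasible because the furan holds C5 and C8 cis on C6=C7 and the chain between the two five-membered rings contains only three sp3 atoms (C4, C5, C9), which leaves few rotors to freeze and few transannular hydrogens. The new stereocentre C10 is controlled by C4: the tether leaves the dihydrofuran on the face that carries C5, so C9 can reach only the carbonyl face syn to C5, and with C8 lying below the O1 edge the antiperiplanar approach requires the acetyl group in its s-cis rotamer (C=O anti to O1, the dipole-minimised arrangement that monodentate BF3 cannot override by chelation), which corresponds to 10S. The step needs C9 regioselectivity (secured by the enol ether made specifically from the chloro ketone), 1,2- instead of 1,4-addition (C2 is the electron-rich β-carbon of an enol ether) and cyclisation instead of oligomerisation (slow addition to high dilution).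

Step 16
Reactants: 24 (4R,10S)-13-acetoxy-10-hydroxy-1,4:6,12-diepoxygermacra-1,6,11-trien-8-one
Product: 26 (4R,8R,10S)-13-acetoxy-1,4:6,12-diepoxygermacra-1,6,11-triene-8,10-diol, via diethylboron chelate 25 (not isolated)
Conditions: Et2BOMe, THF–MeOH (4:1), −78 °C; NaBH4; then MeOH co-evaporation
Reagents that add atoms: none
Why: Narasaka–Prasad reduction: boron bridges the C10 alkoxide and the C8 carbonyl in a six-membered half-chair chelate and external hydride adds axially, which should give the 1,3-syn diol and hence 8R relative to 10S; acetate, furan and enol ether are inert at −78 °C.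

Step 17
Reactants: 26 (4R,8R,10S)-13-acetoxy-1,4:6,12-diepoxygermacra-1,6,11-triene-8,10-diol
Product: 27 (4R,8R,10S)-13-acetoxy-10-hydroxy-1,4:6,12-diepoxygermacra-1,6,11-trien-8-yl 2-methylprop-2-enoate
Conditions: methacrylic anhydride, Et3N, DMAP (cat.), CH2Cl2, 0 °C to rt
Reagents that add atoms: methacrylic anhydride C=C(C)C(=O)OC(=O)C(C)=C
Why: DMAP-catalysed acylation is selective for the secondary C8 hydroxyl over the hindered tertiary C10 hydroxyl, with retention at C8.

Step 18
Reactants: 27 (4R,8R,10S)-13-acetoxy-10-hydroxy-1,4:6,12-diepoxygermacra-1,6,11-trien-8-yl 2-methylprop-2-enoate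
Product: 29 (4R,8R,10S)-13-acetoxy-1,4-epoxy-6,10-dihydroxy-8-(methacryloyloxy)germacra-1,7(11)-dien-12,6-olide (γ-hydroxybutenolide; both C6 epimers), via furan endoperoxide 28 (not isolated)
Conditions: O2, visible light, tetraphenylporphyrin (cat.), iPr2NEt, CH2Cl2, −78 °C
Reagents that add atoms: dioxygen O=O
Why: [4+2] cycloaddition of singlet oxygen to the trialkylfuran (orders of magnitude faster than attack on the enol ether or the electron-poor methacrylate) and base-induced Kornblum–DeLaMare fragmentation of the endoperoxide, in which the amine removes the only bridgehead hydrogen (C12–H), so that the carbonyl should appear at C12 and the hydroxyl at C6.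

Step 19
Reactants: 29 (4R,8R,10S)-13-acetoxy-1,4-epoxy-6,10-dihydroxy-8-(methacryloyloxy)germacra-1,7(11)-dien-12,6-olide
Product: 31 (4R,5E,8R,10S)-13-acetoxy-1,4-epoxy-10-hydroxy-8-(methacryloyloxy)germacra-1,5,7(11)-trien-12,6-olide (CNP0394509.1), via hemiketal acetate 30 (not isolated)
Conditions: Ac2O (1.2 equiv), Et3N, DMAP (cat.), CH2Cl2, 0 °C; then DBU, 0 °C to rt
Reagents that add atoms: none
Why: Acylation of the hemiketal hydroxyl (much faster than that of the tertiary C10 hydroxyl) and base-induced elimination of acetic acid across C5–C6 give the γ-ylidene butenolide; only C5 carries hydrogens, and the ten-membered ring admits only the isomer with C4 and C7 cis on C5=C6, which is the E alkene of the target.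

**Compound list**

1 | (S)-but-3-yn-2-ol | C[C@H](O)C#C | starting material
2 | triethyl{[(2S)-but-3-yn-2-yl]oxy}silane | C[C@H](O[Si](CC)(CC)CC)C#C | intermediate
3 | (S)-2-methylglycidol, [(2S)-2-methyloxiran-2-yl]methanol | C[C@]1(CO)CO1 | starting material
4 | [(2R)-2-methyloxiran-2-yl]methyl 4-methylbenzenesulfonate | C[C@]1(COS(=O)(=O)c2ccc(C)cc2)CO1 | intermediate
5 | lithium acetylide of 2 | C[C@H](O[Si](CC)(CC)CC)C#C[Li] | intermediate (not isolated)
6 | (2R,6S)-2-hydroxy-2-methyl-6-[(triethylsilyl)oxy]hept-4-yn-1-yl 4-methylbenzenesulfonate | C[C@H](O[Si](CC)(CC)CC)C#CC[C@](C)(COS(=O)(=O)c1ccc(C)cc1)O | intermediate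
7 | triethyl({(2S)-5-[(2R)-2-methyloxiran-2-yl]pent-3-yn-2-yl}oxy)silane | C[C@H](O[Si](CC)(CC)CC)C#CC[C@]1(C)CO1 | intermediate
8 | 3,4-dibromofuran | Brc1cocc1Br | starting material
9 | (4-bromofuran-3-yl)lithium | [Li]c1cocc1Br | intermediate (not isolated)
10 | 4-bromofuran-3-carbaldehyde | O=Cc1cocc1Br | intermediate
11 | (4-bromofuran-3-yl)methanol | OCc1cocc1Br | intermediate
12 | [(4-bromofuran-3-yl)methoxy](tert-butyl)dimethylsilane | CC(C)(C)[Si](C)(C)OCc1cocc1Br | intermediate
13 | {3-bromo-4-[(tert-butyldimethylsilyloxy)methyl]furan-2-yl}lithium | [Li]c1occ(CO[Si](C)(C)C(C)(C)C)c1Br | intermediate (not isolated)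
14 | (2R,6S)-1-{3-bromo-4-[(tert-butyldimethylsilyloxy)methyl]furan-2-yl}-2-methyl-6-[(triethylsilyl)oxy]hept-4-yn-2-ol | C[C@H](O[Si](CC)(CC)CC)C#CC[C@](C)(Cc1occ(CO[Si](C)(C)C(C)(C)C)c1Br)O | intermediate
15 | {[4-bromo-5-({(2R)-2-methyl-5-[(1S)-1-(triethylsilyloxy)ethyl]-2,3-dihydrofuran-2-yl}methyl)furan-3-yl]methoxy}(tert-butyl)dimethylsilane | C[C@H](O[Si](CC)(CC)CC)C1=CC[C@](C)(Cc2occ(CO[Si](C)(C)C(C)(C)C)c2Br)O1 | intermediate
16 | 2-chloro-N-methoxy-N-methylacetamide | ClCC(=O)N(C)OC | starting material
17 | 3-furyllithium derived from 15 (Li in place of Br) | C[C@H](O[Si](CC)(CC)CC)C1=CC[C@](C)(Cc2occ(CO[Si](C)(C)C(C)(C)C)c2[Li])O1 | intermediate (not isolated)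
18 | 2-chloro-1-{4-[(tert-butyldimethylsilyloxy)methyl]-2-({(2R)-2-methyl-5-[(1S)-1-(triethylsilyloxy)ethyl]-2,3-dihydrofuran-2-yl}methyl)furan-3-yl}ethan-1-one | C[C@H](O[Si](CC)(CC)CC)C1=CC[C@](C)(Cc2occ(CO[Si](C)(C)C(C)(C)C)c2C(=O)CCl)O1 | intermediate
19 | 2-chloro-1-[4-(hydroxymethyl)-2-({(2R)-5-[(1S)-1-hydroxyethyl]-2-methyl-2,3-dihydrofuran-2-yl}methyl)furan-3-yl]ethan-1-one | C[C@H](O)C1=CC[C@](C)(Cc2occ(CO)c2C(=O)CCl)O1 | intermediate
20 | [4-(chloroacetyl)-5-({(2R)-5-[(1S)-1-hydroxyethyl]-2-methyl-2,3-dihydrofuran-2-yl}methyl)furan-3-yl]methyl acetate | C[C@H](O)C1=CC[C@](C)(Cc2occ(COC(C)=O)c2C(=O)CCl)O1 | intermediate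
21 | [5-{[(2R)-5-acetyl-2-methyl-2,3-dihydrofuran-2-yl]methyl}-4-(chloroacetyl)furan-3-yl]methyl acetate | CC(=O)C1=CC[C@](C)(Cc2occ(COC(C)=O)c2C(=O)CCl)O1 | intermediate
22 | [5-{[(2R)-5-acetyl-2-methyl-2,3-dihydrofuran-2-yl]methyl}-4-[1-(trimethylsilyloxy)ethenyl]furan-3-yl]methyl acetate | CC(=O)C1=CC[C@](C)(Cc2occ(COC(C)=O)c2C(=C)O[Si](C)(C)C)O1 | intermediate
23 | 10-O-difluoroboryl aldolate of 24 | O=C1C[C@](C)(OB(F)F)C2=CC[C@](C)(Cc3occ(COC(C)=O)c31)O2 | intermediate (not isolated)
24 | (4R,10S)-13-acetoxy-10-hydroxy-1,4:6,12-diepoxygermacra-1,6,11-trien-8-one | O=C1C[C@](C)(O)C2=CC[C@](C)(Cc3occ(COC(C)=O)c31)O2 | intermediate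
25 | 10-O-diethylboryl chelate of 24 | O=C1C[C@](C)(OB(CC)CC)C2=CC[C@](C)(Cc3occ(COC(C)=O)c31)O2 | intermediate (not isolated)
26 | (4R,8R,10S)-13-acetoxy-1,4:6,12-diepoxygermacra-1,6,11-triene-8,10-diol | O[C@@H]1C[C@](C)(O)C2=CC[C@](C)(Cc3occ(COC(C)=O)c31)O2 | intermediate
27 | (4R,8R,10S)-13-acetoxy-10-hydroxy-1,4:6,12-diepoxygermacra-1,6,11-trien-8-yl 2-methylprop-2-enoate | C=C(C)C(=O)O[C@@H]1C[C@](C)(O)C2=CC[C@](C)(Cc3occ(COC(C)=O)c31)O2 | intermediate
28 | furan endoperoxide of 27 (O2 bridging C6 and C12) | C=C(C)C(=O)O[C@@H]1C[C@](C)(O)C2=CC[C@](C)(CC34OOC(O3)C(COC(C)=O)=C41)O2 | intermediate (not isolated)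
29 | (4R,8R,10S)-13-acetoxy-1,4-epoxy-6,10-dihydroxy-8-(methacryloyloxy)germacra-1,7(11)-dien-12,6-olide (both C6 epimers) | C=C(C)C(=O)O[C@@H]1C[C@](C)(O)C2=CC[C@](C)(CC3(O)OC(=O)C(COC(C)=O)=C31)O2 | intermediate
30 | 6-O-acetate of 29 | C=C(C)C(=O)O[C@@H]1C[C@](C)(O)C2=CC[C@](C)(CC3(OC(C)=O)OC(=O)C(COC(C)=O)=C31)O2 | intermediate (not isolated)
31 | (4R,5E,8R,10S)-13-acetoxy-1,4-epoxy-10-hydroxy-8-(methacryloyloxy)germacra-1,5,7(11)-trien-12,6-olide (CNP0394509.1) | C=C(C)C(=O)O[C@@H]1C[C@](C)(O)C2=CC[C@](C)(/C=C3/OC(=O)C(COC(C)=O)=C31)O2 | target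

**Step count and risks**

Total step count: 19. Longest linear sequence: 15 steps (steps 1, 3, 4 and 8 to 19; the furan branch, steps 5 to 19, is equally long).

The three steps most likely to fail:

Step 15 (key ring closure). The nine-/ten-membered closure may be outrun by intermolecular aldol addition, by protodesilylation of the enol ether, or by Lewis-acid-induced dehydration or retro-aldol opening of the adduct. Facial selectivity at C10 would erode if the s-trans acetyl rotamer takes part. The fallback sets out from 22 and activates the nucleophile instead of the ketone. Catalytic Bu4N[Ph3SiF2] in THF at −78 °C, under the same high dilution, frees the enolate, which should add through the same extended geometry. The trimethylsilyl group is then passed on to the tertiary alkoxide (fluoride-initiated silyl-transfer aldol), giving the 10-O-trimethylsilyl ether of the ketol F1, which cannot revert. Et3N·3HF removes the silyl group and the route is rejoined at 24.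

Step 18 (furan photooxygenation). Singlet oxygen may also attack the electron-rich C1=C2 enol ether (dioxetane formation or ene reaction), and over-oxidation may follow, so chemoselectivity could be lost. The fallback sets out from 27 and masks the enol ether first. Methanol with a trace of pyridinium p-toluenesulfonate adds across C1=C2 to give the C1 methyl ketal F2. Photooxygenation as in step 18 then runs via the furan endoperoxide F3 to the hydroxybutenolide ketal F4. Acetylation to the hemiketal acetate F5 and DBU elimination as in step 19 give the ylidene butenolide ketal F6. Me3SiOTf with iPr2NEt then expels methanol from C1 toward C2 (ketal-to-enol-ether conversion) while silylating the C10 hydroxyl, giving the 10-O-trimethylsilyl enol ether F7. Et3N·3HF returns the route at 31.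

Step 16 (1,3-syn reduction). The medium ring may not allow the six-membered boron chelate, so that ring conformation rather than chelation decides the hydride face and the facial selectivity at C8 is poor. The fallback sets out from 24 and uses reagent control instead of substrate control. A CBS reduction with (S)-2-methyl-CBS-oxazaborolidine and catecholborane in toluene at −78 °C, with the furyl group acting as the large ketone substituent, should deliver the 8R alcohol and rejoins the route at 26. This fallback makes no new compound (F0).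

Further compounds
F1 | step 15 | 10-O-trimethylsilyl ether of ketol 24 | O=C1C[C@](C)(O[Si](C)(C)C)C2=CC[C@](C)(Cc3occ(COC(C)=O)c31)O2
F2 | step 18 | C1 methyl ketal of 27 (methanol adduct of the enol ether; C1 epimers) | C=C(C)C(=O)O[C@@H]1C[C@](C)(O)C2(OC)CC[C@](C)(Cc3occ(COC(C)=O)c31)O2
F3 | step 18 | furan endoperoxide of F2 | C=C(C)C(=O)O[C@@H]1C[C@](C)(O)C2(OC)CC[C@](C)(CC34OOC(O3)C(COC(C)=O)=C41)O2
F4 | step 18 | γ-hydroxybutenolide C1 methyl ketal | C=C(C)C(=O)O[C@@H]1C[C@](C)(O)C2(OC)CC[C@](C)(CC3(O)OC(=O)C(COC(C)=O)=C31)O2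
F5 | step 18 | 6-O-acetate of F4 | C=C(C)C(=O)O[C@@H]1C[C@](C)(O)C2(OC)CC[C@](C)(CC3(OC(C)=O)OC(=O)C(COC(C)=O)=C31)O2
F6 | step 18 | (5E)-ylidene butenolide C1 methyl ketal | C=C(C)C(=O)O[C@@H]1C[C@](C)(O)C2(OC)CC[C@](C)(/C=C3/OC(=O)C(COC(C)=O)=C31)O2
F7 | step 18 | 10-O-trimethylsilyl ether of 31 | C=C(C)C(=O)O[C@@H]1C[C@](C)(O[Si](C)(C)C)C2=CC[C@](C)(/C=C3/OC(=O)C(COC(C)=O)=C31)O2
F0 | step 16 | none | none
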